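At early times ring climbs faster the more activator is charged, and that early rise is what I read first.

| setting | green | teal | violet | dusk | winter |
|---|---|---|---|---|---|
| substrate | 0.10 M | 0.10 M | 0.10 M | 0.10 M | 0.10 M |
| activator | 0.091 M | 0.13 M | 0.19 M | 0.240 M | 0.0800 M |
| remark | run made earlier | run made earlier | run made earlier |  |  |
| time |  |  |  | 10 h | 10 h |

| run | time / h | ring / % |
|---|---|---|
| green | 0.417 | 12.4 |
| green | 1.33 | 30.6 |
| green | 2.50 | 41.1 |
| green | 4.00 | 47.6 |
| green | 5.00 | 50.4 |
| teal | 0.417 | 16.9 |
| teal | 0.833 | 30.6 |
| teal | 1.33 | 39.6 |
| teal | 2.50 | 50.7 |
| teal | 5.00 | 60.9 |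
| violet | 0.417 | 23.3 |
| violet | 0.833 | 39.4 |
| violet | 1.33 | 49.9 |
| violet | 2.50 | 61.2 |
| violet | 5.00 | 67.9 |

(readings scatter by 0.3 percentage points)

- which of the two there is more of at the end, counted by the substrate in each, dusk (open dimer / ring)
- which of the two there is more of at the end, counted by the substrate in each, winter (open dimer / ring)
- final ring, as a percentage of the substrate charged, in dusk
- final ring, as a percentage of the substrate charged, in winter

- percent here means substrate units held: one open dimer counts as two
- the earlier runs were read with a standard deviation of 0.3 percentage points
- a reading or a percentage of ring counts all its forms, free or not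

I define k as the fraction of substrate turned to ring per hour per mole per litre of activator, taken from the first reading of a run. Green gives

k = 3.27 L mol⁻¹ h⁻¹

and violet gives 2.94 L mol⁻¹ h⁻¹, so I carry green's reading. With one partner held at level c, the other falls in a pseudo-first-order way, with half-life τ = ln(2)/(k c). I then count how many τ fit into 10 h, assuming each substrate spends at most one activator.

For dusk there are two ways to count. Holding activator at its charge gives

τ = 0.884 h, substrate left 0.0393%.

Holding it at the floor, charge minus substrate, gives

τ = 1.52 h, substrate left 1.03%.

Both leave dusk with little substrate, so I trust that.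

For winter the activator charge is smaller than the substrate charge, so there is no floor. Holding activator at its charge gives

substrate left 7.31%.

Letting both partners fall together, as if both stood at the activator charge, gives

substrate left 27.7%.

These two part, and the first one cheats: it keeps activator at 0.0800 M for the whole 10 h while activator is being spent. So I expect winter still to be moving at 10 h.

The forecast calls ring for dusk and ring for winter, with 73% and 51.5% of ring, and says “Both new runs should be essentially finished by 10 h”. On winter I differ from it.

The flask gives 71.2% of ring in dusk and 53.7% in winter, with ring ahead in both, as forecast. Free substrate stands at 0.012% in dusk and 9.2% in winter, whose ring reaches 63.4% after 100 h.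

    substrate + ring ⇌ idle adduct, settled at all times (K = 14.0 L mol⁻¹)
    ring → over-reaction product (k = 4.40 × 10⁻⁵ h⁻¹)
    substrate + activated form → open dimer (k = 40.0 L mol⁻¹ h⁻¹)
    activated form → ring (k = 6.00 h⁻¹)
    substrate + activator → activated form (k = 9.10 L mol⁻¹ h⁻¹)

The forecast's call for ring changes in the flask like winter but with 0.40 M of substrate. There activator is the limiting reagent, and with substrate taken as held at its charge my ring-based k gives τ = 0.530 h, so 10 h holds 18.9 such half-lives; the uptake constant of the scheme, 9.1 L mol⁻¹ h⁻¹, gives a shorter τ of 0.190 h. That flask ends with activator at 0% of its own charge, ring at 6.48%, open dimer at 27.0% and substrate at 61%.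

The data come from a simulation for an exercise.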